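**Strategy.** Ring B is cut at C7–C8 and C9–C10. This turns ring C into its C8–C9 aryne and leaves C7=C6–C5=C10 as a diene that hangs from the thujane through the two-atom tether C4'–C10'. The cue is that C8 and C9, neighbours in ring C, each carry exactly one bond into the rest of ring B (to C7 and to C10). A single intramolecular aryne Diels–Alder reaction then closes ring B and the cyclopentane C14–C8–C7–C10'–C4' and sets C7 and the C10 quaternary centre. The precursor is a 4'-aryl thujane with fluorine on C8, hydrogen on C9 between fluorine and the C11 methoxy group, and the (10'S)-silyloxy dienyl chain on C4'.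

Key step: step 15

**Remarks on the chemistry**
- Numbering: abietane C1–C20. Thujane atoms are primed: C1' carries the isopropyl group, C2' and C3' are the ring CH2 groups, C4' is the quaternary (later spiro) carbon, C5' is the cyclopropane CH, C6' the cyclopropane CH2, C10' the carbinol carbon.
- The aryne leaving group is fluoride on C8, so the proton to be removed is H9, which is unhindered and flanked by F and OMe. A halide on C9 would require removal of H8, which is shielded by the quaternary C4'.
- The arene is functionalised at C14 by electrophilic substitution para to the C11 methoxy group. Lithiation of the dimethyl ether would occur next to oxygen, at C9.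
- Assumption: the cis A/B fusion (H5 and the C20 methyl on one face) and the C10' configuration are taken as drawn in the target SMILES.

**Route**

Step 1
Reactants: 1 3-isopropylcatechol
Product: 2 3-isopropylveratrole (1,2-dimethoxy-3-isopropylbenzene)
Conditions: MeI, K2CO3, acetone, reflux
Reagents that add atoms: iodomethane, CI
Why: Williamson ether synthesis; both phenoxides are methylated by SN2 on MeI, and the methyl ethers tolerate every organolithium and Lewis-acid step up to step 18.

Step 2
Reactants: 2 3-isopropylveratrole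
Product: 3 1-bromo-2-isopropyl-3,4-dimethoxybenzene (bromine on C14)
Conditions: NBS, MeCN, 0 °C to rt
Reagents that add atoms: N-bromosuccinimide, O=C1CCC(=O)N1Br
Why: Electrophilic aromatic bromination; only the C11 methoxy group can lie in the ring plane (the C12 methoxy is twisted by its two ortho neighbours), so bromine should enter para to it at C14, as with 2,3-dimethoxytoluene.

Step 3
Reactants: 3 1-bromo-2-isopropyl-3,4-dimethoxybenzene
Product: 5 2-isopropyl-3,4-dimethoxybenzaldehyde, via aryllithium 4 (not isolated)
Conditions: n-BuLi, THF, −78 °C; DMF, −78 °C to rt; H2O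
Reagents that add atoms: N,N-dimethylformamide, CN(C)C=O
Why: Bromine–lithium exchange and formylation of the aryllithium with DMF (Bouveault aldehyde synthesis) put the future C10' carbon on C14.

Step 4
Reactants: 5 2-isopropyl-3,4-dimethoxybenzaldehyde
Product: 8 6-fluoro-2-isopropyl-3,4-dimethoxybenzaldehyde (fluorine on C8), via amino alkoxide 6 (not isolated), via lithiated amino alkoxide 7 (not isolated)
Conditions: LiN(Me)CH2CH2NMe2 (from the diamine and n-BuLi), THF, −20 °C; n-BuLi, −20 °C; NFSI, −78 °C to rt; H2O
Reagents that add atoms: N-fluorobenzenesulfonimide, O=S(=O)(c1ccccc1)N(F)S(=O)(=O)c1ccccc1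
Why: Directed ortho-lithiation; the lithium α-amino alkoxide masks the aldehyde and steers n-BuLi to its only free ortho position C8 in preference to the methoxy-flanked C9, and the aryllithium is fluorinated by NFSI (electrophilic fluorination of an aryllithium).

Step 5
Reactants: 9 (1R,5R)-(+)-sabinene
Product: 11 sabina ketone ((1S,5R)-5-isopropylbicyclo[3.1.0]hexan-2-one), via ozonide 10 (not isolated)
Conditions: O3, CH2Cl2, −78 °C; Me2S, −78 °C to rt
Reagents that add atoms: ozone, [O-][O+]=O
Why: Ozonolysis with reductive work-up cleaves the exocyclic C4'=C10' bond and leaves the cyclopropane and both stereocentres untouched.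

Step 6
Reactants: 11 sabina ketone
Product: 12 sabina ketone 2,4,6-triisopropylbenzenesulfonylhydrazone
Conditions: 2,4,6-triisopropylbenzenesulfonyl hydrazide, THF, rt
Reagents that add atoms: 2,4,6-triisopropylbenzenesulfonyl hydrazide, CC(C)c1cc(C(C)C)c(S(=O)(=O)NN)c(C(C)C)c1
Why: Condensation to the arenesulfonylhydrazone needed for the Shapiro reaction; the sulfonamide nitrogen should sit syn to the C3' methylene, away from the cyclopropane.

Step 7
Reactants: 12 sabina ketone 2,4,6-triisopropylbenzenesulfonylhydrazone; 8 6-fluoro-2-isopropyl-3,4-dimethoxybenzaldehyde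
Product: 14 (6-fluoro-2-isopropyl-3,4-dimethoxyphenyl)(thuj-3'-en-4'-yl)methanol (both C10' epimers), via vinyllithium 13 (not isolated)
Conditions: n-BuLi (2 equiv), THF, −78 to 0 °C; 8, −78 °C; H2O
Reagents that add atoms: none
Why: Shapiro reaction; deprotonation at N–H and at the C3' methylene, then loss of arenesulfinate and N2, gives the C4' alkenyllithium, which adds 1,2 to aldehyde 8, and the new carbinol centre needs no control because C10' becomes trigonal again in step 9.

Step 8
Reactants: 14 aryl thujenyl methanol
Product: 15 3',4'-epoxy alcohol (epoxide oxygen trans to the cyclopropane CH2)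
Conditions: VO(acac)2 (cat.), t-BuOOH, CH2Cl2, 0 °C
Reagents that add atoms: tert-butyl hydroperoxide, CC(C)(C)OO
Why: Hydroxyl-directed vanadium-catalysed epoxidation of the allylic alcohol is chemoselective over the electron-rich arene, and oxygen should be delivered to the cyclopentene face opposite the cyclopropane methylene C6', which sets C3' and C4'.

Step 9
Reactants: 15 3',4'-epoxy alcohol
Product: 16 4'-aryl-3'-hydroxythujan-10'-al (aryl cis, CHO and 3'-OH trans to the cyclopropane CH2)
Conditions: BF3·OEt2, CH2Cl2, −78 °C
Reagents that add atoms: none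
Why: Semipinacol rearrangement of a 2,3-epoxy alcohol; as the Lewis acid opens the epoxide at the tertiary C4', the electron-rich aryl group (para-methoxy to the migrating carbon) shifts from C10' to C4' anti to the departing oxygen, so it lands on the cyclopropane face and fixes the quaternary stereocentre while C10' becomes the aldehyde.

Step 10
Reactants: 16 4'-aryl-3'-hydroxythujan-10'-al
Product: 17 3'-O-(imidazol-1-ylthiocarbonyl) derivative of 16
Conditions: 1,1'-thiocarbonyldiimidazole, DMAP (cat.), ClCH2CH2Cl, 60 °C
Reagents that add atoms: 1,1'-thiocarbonyldiimidazole, S=C(n1ccnc1)n1ccnc1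
Why: Thioacylation of the secondary C3' alcohol under neutral conditions (first stage of the Barton–McCombie deoxygenation), which avoids the alkoxide that could open the β-hydroxy aldehyde by retro-aldol cleavage.

Step 11
Reactants: 17 3'-O-(imidazol-1-ylthiocarbonyl) aldehyde
Product: 18 (4'S)-4'-(6-fluoro-2-isopropyl-3,4-dimethoxyphenyl)thujan-10'-al
Conditions: Bu3SnH, AIBN (cat.), PhSeSePh (cat.), toluene, 90 °C
Reagents that add atoms: none
Why: Barton–McCombie deoxygenation; the stannyl radical adds to C=S, the secondary C3' radical (not cyclopropylcarbinyl) is released and reduced, and catalytic PhSeSePh supplies PhSeH as a fast hydrogen donor so that reduction outruns 1,2-formyl migration.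

Step 12
Reactants: 19 β-cyclocitral
Product: 20 (E)-2-(2-iodovinyl)-1,3,3-trimethylcyclohexene
Conditions: CHI3, CrCl2, THF, 0 °C to rt
Reagents that add atoms: iodoform, IC(I)I
Why: Takai olefination; the geminal dichromium reagent formed from CHI3 and CrCl2 adds to the hindered aldehyde and eliminates to the (E)-iodoalkene, the future C7=C6 bond.

Step 13
Reactants: 20 (E)-2-(2-iodovinyl)-1,3,3-trimethylcyclohexene; 18 4'-aryl-thujan-10'-al
Product: 22 (10'S)-dienyl carbinol (4'-aryl thujane with C10'H(OH)–CH=CH–(2,6,6-trimethylcyclohexenyl) on C4'), via dienyllithium 21 (not isolated)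
Conditions: t-BuLi (2 equiv), Et2O, −78 °C; 18, THF, −78 °C; H2O
Reagents that add atoms: none
Why: Iodine–lithium exchange with retention of the (E) geometry and 1,2-addition to the α-quaternary aldehyde; Felkin–Anh attack anti to the aryl group and past the C3' methylene (carbonyl oxygen on the side of the cyclopropyl methine C5') should favour the (10'S) alcohol.

Step 14
Reactants: 22 (10'S)-dienyl carbinol
Product: 23 tert-butyldimethylsilyl ether of 22 (cycloaddition precursor)
Conditions: TBSOTf, 2,6-lutidine, CH2Cl2, 0 °C
Reagents that add atoms: tert-butyldimethylsilyl trifluoromethanesulfonate, CC(C)(C)[Si](C)(C)OS(=O)(=O)C(F)(F)F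
Why: Silylation of the hindered secondary allylic alcohol with a silyl triflate and a non-nucleophilic base; the bulky silyl ether is inert to lithium amides and is the steric control element of step 15.

Step 15
Reactants: 23 8-fluoroaryl thujane with the C10' silyloxy dienyl chain
Product: 26 hexacyclic 5-ene (1,4-dihydronaphthalene ring B), via aryllithium 24 (not isolated), via aryne 25 (not isolated)
Conditions: lithium 2,2,6,6-tetramethylpiperidide (from n-BuLi and the amine), THF, high dilution, −78 °C, then warm to 0 °C; H2O
Reagents that add atoms: none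
Why: The lithium amide removes H9, the only aromatic hydrogen, which is acidified by the flanking C8 fluorine and C11 methoxy group; on warming, aryllithium 24 expels LiF and the C8–C9 aryne 25 adds suprafacially with its in-plane π bond to C7 and C10 of the tethered diene in a concerted [4+2] that forms C7–C8 and C9–C10. The closest known reaction type is the intramolecular aryne Diels–Alder reaction of base-generated arynes with acyclic dienes on short tethers. Ring B is closed as the cycloadduct ring, with both new bonds in it; the cyclopentane C14–C8–C7–C10'–C4' is closed by the C7–C8 bond alone in the 5-exo sense, since the two-atom tether C4'–C10' links C14 to the diene terminus C7 and C6 stays outside that ring. C7 is set by the C10' stereocentre, because the diene should add through the conformer in which C6 lies on the cyclopentane face opposite the bulky silyloxy group (H7 and OSi cis); C10 is set by C7, because suprafacial addition keeps the two inside groups of the diene, H7 and the C20 methyl, on one face of ring B. The step needs π-facial selectivity of the diene and chemoselectivity for cycloaddition over ene-type hydrogen transfer (C20 methyl, C10'–H) and amine addition; the silyl ether beside the quaternary C4' provides the first, and the short tether, high dilution, low temperature and a non-nucleophilic amide support the second.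

Step 16
Reactants: 26 hexacyclic 5-ene
Product: 27 5,6-epoxide (oxygen on the ring-B face opposite the C20 methyl)
Conditions: mCPBA, NaHCO3, CH2Cl2, 0 °C
Reagents that add atoms: 3-chloroperoxybenzoic acid, OOC(=O)c1cccc(Cl)c1
Why: Prilezhaev epoxidation of the only alkene; the peracid should approach the trisubstituted 5-ene anti to the pseudo-axial C20 methyl, which defines C5 and C6 for the hydride shift that follows.

Step 17
Reactants: 27 5,6-epoxide
Product: 28 6-ketone with H5 cis to the C20 methyl
Conditions: BF3·OEt2 (cat.), toluene, −78 to −40 °C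
Reagents that add atoms: none
Why: Meinwald rearrangement; Lewis-acid opening of the epoxide at the tertiary C5 with 1,2-shift of H6, which is antiperiplanar to the breaking C5–O bond, gives the C6 ketone and places H5 on the C20 face (cis ring fusion) without any enolate.

Step 18
Reactants: 28 6-ketone
Product: 29 11,12-catechol with free C10' hydroxyl
Conditions: BBr3, CH2Cl2, −78 to 0 °C; MeOH, 0 °C
Reagents that add atoms: none
Why: Lewis-acid ether cleavage; BBr3 demethylates both aryl ethers by bromide attack on the O-methyl groups of the boron complexes, the silyl ether falls to boron–oxygen exchange and the HBr/MeOH quench, and the low temperature should spare the cyclopropane and the β-hydroxy ketone.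

Step 19
Reactants: 29 catechol hydroxy ketone
Product: 31 CNP0178265.1 (target), via ortho-quinone 30 (not isolated)
Conditions: Ag2O, Et2O, rt
Reagents that add atoms: none
Why: Oxidation of the catechol to the ortho-quinone, followed by spontaneous prototropic shift of the acidic H7 (α to the C6 ketone) to O11, gives the 11-hydroxy quinone methide; C7 becomes trigonal, so its earlier configuration is of no consequence.

**Compound list**

1 | 3-isopropylcatechol | CC(C)c1cccc(O)c1O | starting material
2 | 3-isopropylveratrole (1,2-dimethoxy-3-isopropylbenzene) | CC(C)c1cccc(OC)c1OC | intermediate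
3 | 1-bromo-2-isopropyl-3,4-dimethoxybenzene (Br on C14) | CC(C)c1c(Br)ccc(OC)c1OC | intermediate
4 | 2-isopropyl-3,4-dimethoxyphenyllithium (not isolated) | CC(C)c1c([Li])ccc(OC)c1OC | intermediate
5 | 2-isopropyl-3,4-dimethoxybenzaldehyde | CC(C)c1c(C=O)ccc(OC)c1OC | intermediate
6 | lithium α-amino alkoxide of 5 with N,N,N'-trimethylethylenediamine (not isolated) | CC(C)c1c(C(O[Li])N(C)CCN(C)C)ccc(OC)c1OC | intermediate
7 | C8-lithiated α-amino alkoxide (not isolated) | CC(C)c1c(C(O[Li])N(C)CCN(C)C)c([Li])cc(OC)c1OC | intermediate
8 | 6-fluoro-2-isopropyl-3,4-dimethoxybenzaldehyde (F on C8) | CC(C)c1c(C=O)c(F)cc(OC)c1OC | intermediate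
9 | (1R,5R)-(+)-sabinene | C=C1CC[C@]2(C(C)C)C[C@@H]21 | starting material
10 | sabinene secondary ozonide, spiro-1,2,4-trioxolane on C4', both spiro epimers (not isolated) | C1OC2(CC[C@]3(C(C)C)C[C@@H]32)OO1 | intermediate
11 | sabina ketone, (1S,5R)-5-isopropylbicyclo[3.1.0]hexan-2-one | O=C1CC[C@]2(C(C)C)C[C@@H]21 | intermediate
12 | sabina ketone 2,4,6-triisopropylbenzenesulfonylhydrazone (sulfonamide N syn to C3') | CC(C)c1cc(C(C)C)c(S(=O)(=O)N/N=C2\CC[C@]3(C(C)C)C[C@@H]32)c(C(C)C)c1 | intermediate
13 | thuj-3'-en-4'-yllithium, sabinene configuration at C1' and C5' (not isolated) | [Li]C1=CC[C@]2(C(C)C)C[C@@H]21 | intermediate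
14 | (6-fluoro-2-isopropyl-3,4-dimethoxyphenyl)(thuj-3'-en-4'-yl)methanol, both C10' epimers | CC(C)c1c(C(O)C2=CC[C@]3(C(C)C)C[C@@H]32)c(F)cc(OC)c1OC | intermediate
15 | 3',4'-epoxide of 14, epoxide oxygen trans to the cyclopropane CH2, both C10' epimers | CC(C)c1c(C(O)[C@]23O[C@H]2C[C@]4(C(C)C)C[C@@H]43)c(F)cc(OC)c1OC | intermediate
16 | 4'-aryl-3'-hydroxythujan-10'-al: aryl on C4' cis to the cyclopropane CH2, CHO and 3'-OH trans to it | CC(C)c1c([C@]2(C=O)[C@@H](O)C[C@]3(C(C)C)C[C@@H]32)c(F)cc(OC)c1OC | intermediate
17 | 3'-O-(imidazol-1-ylthiocarbonyl) derivative of 16 | CC(C)c1c([C@]2(C=O)[C@@H](OC(=S)n4ccnc4)C[C@]3(C(C)C)C[C@@H]32)c(F)cc(OC)c1OC | intermediate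
18 | (4'S)-4'-(6-fluoro-2-isopropyl-3,4-dimethoxyphenyl)thujan-10'-al (aryl cis to the cyclopropane CH2) | CC(C)c1c([C@]2(C=O)CC[C@]3(C(C)C)C[C@@H]32)c(F)cc(OC)c1OC | intermediate
19 | β-cyclocitral | CC1=C(C=O)C(C)(C)CCC1 | starting material
20 | (E)-2-(2-iodovinyl)-1,3,3-trimethylcyclohexene | CC1=C(/C=C/I)C(C)(C)CCC1 | intermediate
21 | (E)-2-(2,6,6-trimethylcyclohex-1-enyl)vinyllithium (not isolated) | CC1=C(/C=C/[Li])C(C)(C)CCC1 | intermediate
22 | (10'S)-dienyl carbinol: 8-fluoroaryl thujane with C10'H(OH)–(E)-CH=CH–(2,6,6-trimethylcyclohexenyl) on C4' | CC(C)c1c(OC)c(OC)cc(F)c1[C@@]1(CC[C@]2(C(C)C)C[C@@H]21)[C@@H](O)/C=C/C1=C(C)CCCC1(C)C | intermediate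
23 | tert-butyldimethylsilyl ether of 22, the cycloaddition precursor (8-fluoroaryl thujane carrying the C10' silyloxy dienyl chain) | CC(C)c1c(OC)c(OC)cc(F)c1[C@@]1(CC[C@]2(C(C)C)C[C@@H]21)[C@@H](O[Si](C)(C)C(C)(C)C)/C=C/C1=C(C)CCCC1(C)C | intermediate
24 | C9 aryllithium of 23 (not isolated) | CC(C)c1c(OC)c(OC)c([Li])c(F)c1[C@@]1(CC[C@]2(C(C)C)C[C@@H]21)[C@@H](O[Si](C)(C)C(C)(C)C)/C=C/C1=C(C)CCCC1(C)C | intermediate
25 | C8–C9 aryne (not isolated) | CC(C)C1=C(C#CC(OC)=C1OC)[C@@]1(CC[C@]2(C(C)C)C[C@@H]21)[C@@H](O[Si](C)(C)C(C)(C)C)/C=C/C1=C(C)CCCC1(C)C | intermediate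
26 | hexacyclic 5-ene cycloadduct: H7, the C20 methyl and the C10' silyloxy group on one face; 11,12-dimethoxy | CC(C)c1c2c3[C@@H](C=C4C(C)(C)CCC[C@]4(C)c3c(OC)c1OC)[C@H](O[Si](C)(C)C(C)(C)C)[C@]21CC[C@]2(C(C)C)C[C@@H]21 | intermediate
27 | 5,6-epoxide of 26, oxygen on the ring-B face opposite the C20 methyl | CC(C)c1c2c3[C@@H]([C@@H]5O[C@@]54C(C)(C)CCC[C@]4(C)c3c(OC)c1OC)[C@H](O[Si](C)(C)C(C)(C)C)[C@]21CC[C@]2(C(C)C)C[C@@H]21 | intermediate
28 | 6-ketone, H5 cis to the C20 methyl, 11,12-dimethoxy, C10' silyl ether | CC(C)c1c2c3[C@@H](C(=O)[C@@H]4C(C)(C)CCC[C@]4(C)c3c(OC)c1OC)[C@H](O[Si](C)(C)C(C)(C)C)[C@]21CC[C@]2(C(C)C)C[C@@H]21 | intermediate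
29 | 11,12-dihydroxy 6-ketone with free C10' hydroxyl | CC(C)c1c2c3[C@@H](C(=O)[C@@H]4C(C)(C)CCC[C@]4(C)c3c(O)c1O)[C@H](O)[C@]21CC[C@]2(C(C)C)C[C@@H]21 | intermediate
30 | 11,12-ortho-quinone (not isolated) | CC(C)C1=C2C3[C@@H](C(=O)[C@@H]4C(C)(C)CCC[C@]4(C)C=3C(=O)C1=O)[C@H](O)[C@]21CC[C@]2(C(C)C)C[C@@H]21 | intermediate
31 | CNP0178265.1 | CC(C)C1=C2C3=C(C(=O)[C@@H]4C(C)(C)CCC[C@]4(C)C3=C(O)C1=O)[C@H](O)[C@]21CC[C@]2(C(C)C)C[C@@H]21 | target

**Step count and risk**

Total step count: 19. Longest linear sequence: 16 steps (steps 1–4, 7–11, 13–19).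

Steps most likely to fail:

Step 15. After LiF is lost, the aryne may be diverted by hydrogen transfer from the C20 methyl or from C10'–H (ene pathways) or by amine addition, because the twisted, fully substituted diene terminus closes slowly; the diene may also add through the wrong face. The fallback replaces the aryne by an ortho-quinone as the 2π partner and sets out from 23. NaSEt in DMF at 120 °C should cleave both aryl methyl ethers and leave fluorine and the silyl ether in place, giving the fluoro catechol F1. Ag2O should oxidise it to the 8-fluoro ortho-quinone F2. Heating in toluene should bring its C8=C9 bond into an intramolecular Diels–Alder reaction with the same diene, giving the fluoro enedione adduct F3. Et3N should remove HF and give the ring-B-fused ortho-quinone F4, which is reduced in the same flask with Na2S2O4 to the catechol F5. Methylation with MeI and K2CO3 returns to the route at 26.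

Step 17. Ionisation at C5 may be followed by migration of the C20 methyl or a C4 methyl instead of H6 (skeletal rearrangement), or the β-silyloxy ketone may lose silanol through its C7 enol. The fallback avoids the cation and sets out from 26. Hydroboration–oxidation (BH3·THF; NaOH, H2O2) from the face opposite C20 should give the 6-alcohol F6. Dess–Martin periodinane should give the trans-fused 6-ketone F7. BBr3 followed by MeOH, as in step 18, should give the C5-epimeric catechol F8, and Ag2O, as in step 19, the C5 epimer of the target F9. Equilibration of C5 through the extended dienol with DBU in CH2Cl2 is expected to favour the cis-fused isomer, because the trans-fused 6-ketone suffers eclipsing of the equatorial C4 methyl with the carbonyl and a 1,3-diaxial methyl pair; this returns to the route at 31. With C7 already trigonal, β-elimination at C10' is not possible at that stage.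

Step 13. Facial selectivity in the addition to the α-quaternary aldehyde may be poor, since the two ring carbons flanking C4' differ little in size. The fallback replaces substrate control by reagent control and sets out from the epimer mixture obtained from 18 and 21. Dess–Martin periodinane should oxidise it to the dienone F10. Corey–Bakshi–Shibata reduction (Me-CBS oxazaborolidine, BH3·SMe2; the catalyst enantiomer chosen to deliver the drawn configuration, according to which arm acts as the large group) should return the (10'S) alcohol, which rejoins the route at 22.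

**Further compounds**

F1 | step 15 | fluoro catechol: 23 with both aryl methyl ethers cleaved | CC(C)c1c(O)c(O)cc(F)c1[C@@]1(CC[C@]2(C(C)C)C[C@@H]21)[C@@H](O[Si](C)(C)C(C)(C)C)/C=C/C1=C(C)CCCC1(C)C
F2 | step 15 | 8-fluoro ortho-quinone carrying the silyloxy dienyl thujane | CC(C)C1=C(C(F)=CC(=O)C1=O)[C@@]1(CC[C@]2(C(C)C)C[C@@H]21)[C@@H](O[Si](C)(C)C(C)(C)C)/C=C/C1=C(C)CCCC1(C)C
F3 | step 15 | fluoro enedione Diels–Alder adduct (C8–F and C9–H cis, their configuration not assigned) | CC(C)C1=C2C3(F)[C@@H](C=C4C(C)(C)CCC[C@]4(C)C3C(=O)C1=O)[C@H](O[Si](C)(C)C(C)(C)C)[C@]21CC[C@]2(C(C)C)C[C@@H]21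
F4 | step 15 | ring-B-fused 11,12-ortho-quinone of the 5-ene | CC(C)C1=C2C3[C@@H](C=C4C(C)(C)CCC[C@]4(C)C=3C(=O)C1=O)[C@H](O[Si](C)(C)C(C)(C)C)[C@]21CC[C@]2(C(C)C)C[C@@H]21
F5 | step 15 | catechol corresponding to 26 | CC(C)c1c2c3[C@@H](C=C4C(C)(C)CCC[C@]4(C)c3c(O)c1O)[C@H](O[Si](C)(C)C(C)(C)C)[C@]21CC[C@]2(C(C)C)C[C@@H]21
F6 | step 17 | 6-alcohol from hydroboration (H5 and 6-OH on the face opposite C20) | CC(C)c1c2c3[C@@H]([C@H](O)[C@H]4C(C)(C)CCC[C@]4(C)c3c(OC)c1OC)[C@H](O[Si](C)(C)C(C)(C)C)[C@]21CC[C@]2(C(C)C)C[C@@H]21
F7 | step 17 | trans-fused 6-ketone (C5 epimer of 28) | CC(C)c1c2c3[C@@H](C(=O)[C@H]4C(C)(C)CCC[C@]4(C)c3c(OC)c1OC)[C@H](O[Si](C)(C)C(C)(C)C)[C@]21CC[C@]2(C(C)C)C[C@@H]21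
F8 | step 17 | C5 epimer of catechol 29 | CC(C)c1c2c3[C@@H](C(=O)[C@H]4C(C)(C)CCC[C@]4(C)c3c(O)c1O)[C@H](O)[C@]21CC[C@]2(C(C)C)C[C@@H]21
F9 | step 17 | C5 epimer of the target | CC(C)C1=C2C3=C(C(=O)[C@H]4C(C)(C)CCC[C@]4(C)C3=C(O)C1=O)[C@H](O)[C@]21CC[C@]2(C(C)C)C[C@@H]21
F10 | step 13 | C10' dienone (ketone of 22) | CC(C)c1c(OC)c(OC)cc(F)c1[C@@]1(CC[C@]2(C(C)C)C[C@@H]21)C(=O)/C=C/C1=C(C)CCCC1(C)C
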